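**Retrosynthetic overview**

1. The target (27) ⇐ selective allylic oxidation and desilylation ⇐ silyl-protected anhydride 25 ⇐ diacid 24 ⇐ trans-lactone acid 21: the β-hydroxyalkyl succinic anhydride is treated as a disguised paraconic acid (the carbinol O is 1,4 to the carboxyl on the CH2 side).
2. 21 ⇐ hydroxymethyl lactone 19 ⇐ epoxy acetate 15 (key step): the ring CH2–CH bond (C-4/C-3 of the anhydride) is formed by 5-exo ring closure of an acetate enolate onto a cis-epoxide, followed by acyl transfer to the carbinol oxygen.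
3. Enabling feature: ring C-3 and the exocyclic carbinol carbon are vicinal stereocentres carrying the new C–C bond and the OH in an SN2 (anti-addition) relationship, the retron of a cis-2,3-epoxy alcohol; the C-2 carbonyl carbon, taken down to CH2–O, anchors the acetate two atoms from C-3 (a temporary ester tether, cut by the acyl shift and re-oxidised).
4. 15 ⇐ Sharpless epoxidation of (Z)-allylic alcohol 13 ⇐ Lindlar reduction of enynol 12 ⇐ Cu-mediated coupling of propargyl alcohol with allylic bromide 10 ⇐ B-alkyl Suzuki coupling of homofarnesyl-9-BBN (from farnesol) with (Z)-iodide 4 (from butynediol), which fixes the geometry of the later E-enal.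
5. Ring order: oxirane (temporary, step 9) → γ-lactone by C–C closure, then its isomer by acyl shift (step 11) → lactone opened (step 13) → succinic anhydride (step 14).

Key step: step 11

Remark on the chemistry: the β-hydroxyalkyl succinic anhydride is assumed to be kinetically stable in neutral to weakly acidic, non-nucleophilic media (as its isolation implies), so bases and nucleophilic catalysts are avoided once the anhydride is in place.

**Route**

Step 1
Reactants: 1 but-2-yne-1,4-diol
Product: 2 4-[(tert-butyldimethylsilyl)oxy]but-2-yn-1-ol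
Conditions: NaH (1.0 equiv), THF, 0 °C; TBSCl (1.0 equiv), rt
Reagents that add atoms: tert-butyldimethylsilyl chloride, CC(C)(C)[Si](C)(C)Cl
Why: One equivalent of NaH gives the poorly soluble mono-alkoxide of the symmetrical diol, so O-silylation should stop largely at the mono-ether (statistical monoprotection of a symmetrical diol).

Step 2
Reactants: 2 4-[(tert-butyldimethylsilyl)oxy]but-2-yn-1-ol
Product: 4 (Z)-4-[(tert-butyldimethylsilyl)oxy]-3-iodobut-2-en-1-ol, via sodium alkenylaluminate 3 (not isolated)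
Conditions: Red-Al, THF, 0 °C; then I2, −78 → 0 °C
Reagents that add atoms: iodine, II
Why: Alkoxide-directed trans-hydroalumination of the propargylic alcohol puts hydride on C-2 and aluminium on C-3 in a five-membered aluminate, and iodinolysis with retention should give the (Z)-iodide with iodine cis to CH2OH; keeping the aluminate cold is meant to prevent β-elimination of the silyloxy group to an allene.

Step 3
Reactants: 5 (2E,6E)-farnesol
Product: 6 (2E,6E)-farnesal
Conditions: MnO2, CH2Cl2, rt
Reagents that add atoms: none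
Why: MnO2 oxidation of an allylic alcohol to the enal, which should leave the 2E geometry and the isolated alkenes untouched.

Step 4
Reactants: 6 (2E,6E)-farnesal
Product: 7 (3E,7E)-4,8,12-trimethyltrideca-1,3,7,11-tetraene
Conditions: Ph3PCH3Br, KOtBu, THF, 0 °C → rt
Reagents that add atoms: methyltriphenylphosphonium bromide, C[P+](c1ccccc1)(c1ccccc1)c1ccccc1.[Br-]
Why: Wittig methylenation of the enal with the non-stabilised ylide should give the terminal 1,3-diene without touching the 3E olefin.

Step 5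
Reactants: 7 (3E,7E)-4,8,12-trimethyltrideca-1,3,7,11-tetraene; 4 (Z)-4-[(tert-butyldimethylsilyl)oxy]-3-iodobut-2-en-1-ol
Product: 9 (2E,6E,10E)-3-{[(tert-butyldimethylsilyl)oxy]methyl}-7,11,15-trimethylhexadeca-2,6,10,14-tetraen-1-ol, via homofarnesyl-9-BBN 8 (not isolated)
Conditions: 9-BBN-H, THF, 0 °C → rt; then 4, PdCl2(dppf) (5 mol %), AsPh3, Cs2CO3, DMF/H2O, rt
Reagents that add atoms: none
Why: 9-BBN should hydroborate only the monosubstituted terminal alkene of the diene (anti-Markovnikov), and the B-alkyl borane undergoes Suzuki–Miyaura coupling with the vinyl iodide with retention, which fixes the trisubstituted olefin with the two chain CH2 groups cis (the geometry of the future E-enal).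

Step 6
Reactants: 9 (2E,6E,10E)-3-{[(tert-butyldimethylsilyl)oxy]methyl}-7,11,15-trimethylhexadeca-2,6,10,14-tetraen-1-ol
Product: 10 (2E,6E,10E)-1-bromo-3-{[(tert-butyldimethylsilyl)oxy]methyl}-7,11,15-trimethylhexadeca-2,6,10,14-tetraene
Conditions: CBr4, PPh3, 2,6-lutidine, CH2Cl2, −20 → 0 °C
Reagents that add atoms: carbon tetrabromide, BrC(Br)(Br)Br
Why: Appel bromination of the primary allylic alcohol under buffered, cold conditions should proceed by SN2 without allylic transposition or loss of the silyl ether.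

Step 7
Reactants: 10 (2E,6E,10E)-1-bromo-3-{[(tert-butyldimethylsilyl)oxy]methyl}-7,11,15-trimethylhexadeca-2,6,10,14-tetraene; 11 prop-2-yn-1-ol
Product: 12 (5E,9E,13E)-6-{[(tert-butyldimethylsilyl)oxy]methyl}-10,14,18-trimethylnonadeca-5,9,13,17-tetraen-2-yn-1-ol
Conditions: CuI, NaI, K2CO3, DMF, rt
Reagents that add atoms: none
Why: Copper(I)-mediated coupling of the terminal alkyne with the primary allylic bromide (Finkelstein activation by NaI) should occur at the unhindered CH2 terminus (SN2, not SN2′ at the fully substituted carbon) and give the skipped enyne.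

Step 8
Reactants: 12 (5E,9E,13E)-6-{[(tert-butyldimethylsilyl)oxy]methyl}-10,14,18-trimethylnonadeca-5,9,13,17-tetraen-2-yn-1-ol
Product: 13 (2Z,5E,9E,13E)-6-{[(tert-butyldimethylsilyl)oxy]methyl}-10,14,18-trimethylnonadeca-2,5,9,13,17-pentaen-1-ol
Conditions: H2 (1 atm), Lindlar catalyst, quinoline, EtOAc, rt
Reagents that add atoms: none
Why: Lindlar semi-hydrogenation adds H2 syn to the alkyne and should stop at the (Z)-allylic alcohol while the trisubstituted olefins are not reduced.

Step 9
Reactants: 13 (2Z,5E,9E,13E)-6-{[(tert-butyldimethylsilyl)oxy]methyl}-10,14,18-trimethylnonadeca-2,5,9,13,17-pentaen-1-ol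
Product: 14 [(2S,3R)-3-[(2E,6E,10E)-3-{[(tert-butyldimethylsilyl)oxy]methyl}-7,11,15-trimethylhexadeca-2,6,10,14-tetraen-1-yl]oxiran-2-yl]methanol
Conditions: Ti(OiPr)4, L-(+)-diethyl tartrate, t-BuOOH, 4 Å MS, CH2Cl2, −20 °C
Reagents that add atoms: tert-butyl hydroperoxide, CC(C)(C)OO
Why: Sharpless asymmetric epoxidation is specific for the allylic alcohol and, with L-(+)-tartrate, should deliver oxygen to the face that gives the (2S,3R)-cis-epoxide, which sets both stereocentres of the target (absolute control by the tartrate; (Z)-substrates react more slowly and usually less selectively).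

Step 10
Reactants: 14 [(2S,3R)-3-[(2E,6E,10E)-3-{[(tert-butyldimethylsilyl)oxy]methyl}-7,11,15-trimethylhexadeca-2,6,10,14-tetraen-1-yl]oxiran-2-yl]methanol
Product: 15 [(2S,3R)-3-[(2E,6E,10E)-3-{[(tert-butyldimethylsilyl)oxy]methyl}-7,11,15-trimethylhexadeca-2,6,10,14-tetraen-1-yl]oxiran-2-yl]methyl acetate
Conditions: Ac2O, pyridine, DMAP (cat.), CH2Cl2, 0 °C
Reagents that add atoms: acetic anhydride, CC(=O)OC(C)=O
Why: Standard O-acetylation of the primary alcohol installs the two-carbon unit (future ring CH2 and its carbonyl) on the oxygen of the future ring carbonyl carbon without opening the epoxide.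

Step 11
Reactants: 15 [(2S,3R)-3-[(2E,6E,10E)-3-{[(tert-butyldimethylsilyl)oxy]methyl}-7,11,15-trimethylhexadeca-2,6,10,14-tetraen-1-yl]oxiran-2-yl]methyl acetate
Product: 19 (4R,5R)-4-(hydroxymethyl)-5-[(2E,6E,10E)-3-{[(tert-butyldimethylsilyl)oxy]methyl}-7,11,15-trimethylhexadeca-2,6,10,14-tetraen-1-yl]dihydrofuran-2(3H)-one, via lithium ester enolate 16 (not isolated), via lithium alkoxide of the first lactone 17 (not isolated), via lithium alkoxide of the rearranged lactone 18 (not isolated)
Conditions: LiHMDS (1.2 equiv), THF (0.02 M), −78 °C → rt; AcOH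
Reagents that add atoms: none
Why: LiHMDS forms lithium enolate 16, whose carbon attacks the proximal oxirane carbon anti to the breaking C–O bond to give alkoxide 17, the closest known reaction type being the intramolecular opening of epoxides by ester- and nitrile-stabilised carbanions. The ring closed in the C–C bond-forming event is the γ-lactone (the anhydride ring at the lactone oxidation level), formed in the 5-exo-tet mode; 6-endo attack at the distal oxirane carbon would need a cation-stabilising group or a Lewis acid, neither of which is present. The ring CH stereocentre is created by inversion at the (2S)-oxirane carbon and the carbinol centre keeps the oxirane oxygen with its (R) configuration, so both are controlled by the epoxide made in step 9. The secondary alkoxide 17 then attacks the lactone carbonyl through a five-membered transition state and takes over the acyl group (translactonisation), which should be driven by the more stable primary alkoxide 18 and the more substituted trans-4,5-lactone, and which cuts the CH2–O tether and frees it for oxidation. The selectivities required are C- over O-alkylation and ring closure over intermolecular Claisen condensation, secured by the five-membered geometry and high dilution. No centre is epimerisable under the conditions, since neither stereocentre is α to a carbonyl group in 17–19.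

Step 12
Reactants: 19 (4R,5R)-4-(hydroxymethyl)-5-[(2E,6E,10E)-3-{[(tert-butyldimethylsilyl)oxy]methyl}-7,11,15-trimethylhexadeca-2,6,10,14-tetraen-1-yl]dihydrofuran-2(3H)-one
Product: 21 (2R,3S)-2-[(2E,6E,10E)-3-{[(tert-butyldimethylsilyl)oxy]methyl}-7,11,15-trimethylhexadeca-2,6,10,14-tetraen-1-yl]-5-oxotetrahydrofuran-3-carboxylic acid, via lactone aldehyde 20 (not isolated)
Conditions: TEMPO (cat.), PhI(OAc)2 (2.5 equiv), MeCN/H2O, rt
Reagents that add atoms: water, O
Why: TEMPO/PhI(OAc)2 in aqueous acetonitrile oxidises the primary alcohol through aldehyde 20 and its hydrate to the carboxylic acid without affecting lactone, silyl ether or olefins; the trans relationship on the lactone is the thermodynamically preferred one, so the now enolisable ring stereocentre is not at risk.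

Step 13
Reactants: 21 (2R,3S)-2-[(2E,6E,10E)-3-{[(tert-butyldimethylsilyl)oxy]methyl}-7,11,15-trimethylhexadeca-2,6,10,14-tetraen-1-yl]-5-oxotetrahydrofuran-3-carboxylic acid
Product: 24 (S)-2-[(R,3E,7E,11E)-4-{[(tert-butyldimethylsilyl)oxy]methyl}-8,12,16-trimethyl-1-[(triethylsilyl)oxy]heptadeca-3,7,11,15-tetraen-1-yl]succinic acid, via dilithium hydroxy succinate 22 (not isolated), via tris(triethylsilyl) derivative 23 (not isolated)
Conditions: LiOH, THF/H2O, rt; evaporation; TESCl, imidazole, DMF, 0 °C → rt; then THF/H2O, 0 °C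
Reagents that add atoms: lithium hydroxide, [Li+].[OH-]; chlorotriethylsilane, CC[Si](Cl)(CC)CC
Why: Hydroxide opens the lactone to the hydroxy dicarboxylate 22, exhaustive silylation gives 23, and water hydrolyses the two silyl esters far faster than the secondary silyl ether, the same sequence that converts γ-butyrolactone into a 4-silyloxybutanoic acid; the carboxylate-flanked stereocentre is not epimerised under these conditions.

Step 14
Reactants: 24 (S)-2-[(R,3E,7E,11E)-4-{[(tert-butyldimethylsilyl)oxy]methyl}-8,12,16-trimethyl-1-[(triethylsilyl)oxy]heptadeca-3,7,11,15-tetraen-1-yl]succinic acid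
Product: 25 (S)-3-[(R,3E,7E,11E)-4-{[(tert-butyldimethylsilyl)oxy]methyl}-8,12,16-trimethyl-1-[(triethylsilyl)oxy]heptadeca-3,7,11,15-tetraen-1-yl]dihydrofuran-2,5-dione
Conditions: DCC (1.05 equiv), CH2Cl2, 0 °C → rt; filtration
Reagents that add atoms: none
Why: Carbodiimide cyclodehydration of a succinic acid gives the five-membered anhydride under neutral conditions, and the silyl ether prevents the competing γ-lactonisation.

Step 15
Reactants: 25 (S)-3-[(R,3E,7E,11E)-4-{[(tert-butyldimethylsilyl)oxy]methyl}-8,12,16-trimethyl-1-[(triethylsilyl)oxy]heptadeca-3,7,11,15-tetraen-1-yl]dihydrofuran-2,5-dione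
Product: 26 (S)-3-[(R,3E,7E,11E)-1-hydroxy-4-(hydroxymethyl)-8,12,16-trimethylheptadeca-3,7,11,15-tetraen-1-yl]dihydrofuran-2,5-dione
Conditions: 48% aq. HF/MeCN (1:19), 0 °C, short reaction time; cold extractive work-up
Reagents that add atoms: none
Why: Dilute HF in acetonitrile should cleave the secondary triethylsilyl and primary allylic TBS ethers quickly under acidic, non-nucleophilic conditions in which a succinic anhydride hydrolyses only slowly and acyl migration to the freed hydroxyl is not base-catalysed.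

Step 16
Reactants: 26 (S)-3-[(R,3E,7E,11E)-1-hydroxy-4-(hydroxymethyl)-8,12,16-trimethylheptadeca-3,7,11,15-tetraen-1-yl]dihydrofuran-2,5-dione
Product: 27 (S)-3-[(R,3E,7E,11E)-4-formyl-1-hydroxy-8,12,16-trimethylheptadeca-3,7,11,15-tetraen-1-yl]dihydrofuran-2,5-dione
Conditions: TEMPO (cat.), PhI(OAc)2 (1.1 equiv), CH2Cl2, rt
Reagents that add atoms: none
Why: Catalytic TEMPO with PhI(OAc)2 in dichloromethane oxidises primary allylic alcohols far faster than secondary ones and is neutral and anhydrous, so the enal should form with the E geometry fixed in step 5 while the secondary alcohol and the anhydride survive.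

**Compound list**

1 | but-2-yne-1,4-diol | OCC#CCO | starting material
2 | 4-[(tert-butyldimethylsilyl)oxy]but-2-yn-1-ol | OCC#CCO[Si](C)(C)C(C)(C)C | intermediate
3 | sodium alkenylaluminate, five-membered 2,5-dihydro-1,2-oxaaluminole with Al bound to the alkoxide O and to C-3 of the alkene and carrying two 2-methoxyethoxy ligands (not isolated) | [Na+].COCCO[Al-]1(OCCOC)OCC=C1CO[Si](C)(C)C(C)(C)C | intermediate
4 | (Z)-4-[(tert-butyldimethylsilyl)oxy]-3-iodobut-2-en-1-ol | OC/C=C(I)/CO[Si](C)(C)C(C)(C)C | intermediate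
5 | (2E,6E)-farnesol | CC(C)=CCC/C(C)=C/CC/C(C)=C/CO | starting material
6 | (2E,6E)-farnesal | CC(C)=CCC/C(C)=C/CC/C(C)=C/C=O | intermediate
7 | (3E,7E)-4,8,12-trimethyltrideca-1,3,7,11-tetraene | CC(C)=CCC/C(C)=C/CC/C(C)=C/C=C | intermediate
8 | 9-[(3E,7E)-4,8,12-trimethyltrideca-3,7,11-trien-1-yl]-9-borabicyclo[3.3.1]nonane (homofarnesyl-9-BBN, not isolated) | CC(C)=CCC/C(C)=C/CC/C(C)=C/CCB1C2CCCC1CCC2 | intermediate
9 | (2E,6E,10E)-3-{[(tert-butyldimethylsilyl)oxy]methyl}-7,11,15-trimethylhexadeca-2,6,10,14-tetraen-1-ol | CC(C)=CCC/C(C)=C/CC/C(C)=C/CC/C(CO[Si](C)(C)C(C)(C)C)=C\CO | intermediate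
10 | (2E,6E,10E)-1-bromo-3-{[(tert-butyldimethylsilyl)oxy]methyl}-7,11,15-trimethylhexadeca-2,6,10,14-tetraene | CC(C)=CCC/C(C)=C/CC/C(C)=C/CC/C(CO[Si](C)(C)C(C)(C)C)=C\CBr | intermediate
11 | prop-2-yn-1-ol | C#CCO | starting material
12 | (5E,9E,13E)-6-{[(tert-butyldimethylsilyl)oxy]methyl}-10,14,18-trimethylnonadeca-5,9,13,17-tetraen-2-yn-1-ol | CC(C)=CCC/C(C)=C/CC/C(C)=C/CC/C(CO[Si](C)(C)C(C)(C)C)=C\CC#CCO | intermediate
13 | (2Z,5E,9E,13E)-6-{[(tert-butyldimethylsilyl)oxy]methyl}-10,14,18-trimethylnonadeca-2,5,9,13,17-pentaen-1-ol | CC(C)=CCC/C(C)=C/CC/C(C)=C/CC/C(CO[Si](C)(C)C(C)(C)C)=C\C/C=C\CO | intermediate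
14 | [(2S,3R)-3-[(2E,6E,10E)-3-{[(tert-butyldimethylsilyl)oxy]methyl}-7,11,15-trimethylhexadeca-2,6,10,14-tetraen-1-yl]oxiran-2-yl]methanol | CC(C)=CCC/C(C)=C/CC/C(C)=C/CC/C(CO[Si](C)(C)C(C)(C)C)=C\C[C@H]1O[C@H]1CO | intermediate
15 | [(2S,3R)-3-[(2E,6E,10E)-3-{[(tert-butyldimethylsilyl)oxy]methyl}-7,11,15-trimethylhexadeca-2,6,10,14-tetraen-1-yl]oxiran-2-yl]methyl acetate | CC(C)=CCC/C(C)=C/CC/C(C)=C/CC/C(CO[Si](C)(C)C(C)(C)C)=C\C[C@H]1O[C@H]1COC(C)=O | intermediate
16 | lithium enolate of acetate 15 (not isolated) | CC(C)=CCC/C(C)=C/CC/C(C)=C/CC/C(CO[Si](C)(C)C(C)(C)C)=C\C[C@H]1O[C@H]1COC(=C)O[Li] | intermediate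
17 | lithium alkoxide of (R)-4-[(1R,3E,7E,11E)-4-{[(tert-butyldimethylsilyl)oxy]methyl}-1-hydroxy-8,12,16-trimethylheptadeca-3,7,11,15-tetraen-1-yl]dihydrofuran-2(3H)-one (first-formed lactone, not isolated) | CC(C)=CCC/C(C)=C/CC/C(C)=C/CC/C(CO[Si](C)(C)C(C)(C)C)=C\C[C@@H](O[Li])[C@@H]1CC(=O)OC1 | intermediate
18 | lithium alkoxide of lactone 19 (rearranged lactone, not isolated) | CC(C)=CCC/C(C)=C/CC/C(C)=C/CC/C(CO[Si](C)(C)C(C)(C)C)=C\C[C@H]1OC(=O)C[C@@H]1CO[Li] | intermediate
19 | (4R,5R)-4-(hydroxymethyl)-5-[(2E,6E,10E)-3-{[(tert-butyldimethylsilyl)oxy]methyl}-7,11,15-trimethylhexadeca-2,6,10,14-tetraen-1-yl]dihydrofuran-2(3H)-one | CC(C)=CCC/C(C)=C/CC/C(C)=C/CC/C(CO[Si](C)(C)C(C)(C)C)=C\C[C@H]1OC(=O)C[C@@H]1CO | intermediate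
20 | (2R,3S)-2-[(2E,6E,10E)-3-{[(tert-butyldimethylsilyl)oxy]methyl}-7,11,15-trimethylhexadeca-2,6,10,14-tetraen-1-yl]-5-oxotetrahydrofuran-3-carbaldehyde (not isolated) | CC(C)=CCC/C(C)=C/CC/C(C)=C/CC/C(CO[Si](C)(C)C(C)(C)C)=C\C[C@H]1OC(=O)C[C@@H]1C=O | intermediate
21 | (2R,3S)-2-[(2E,6E,10E)-3-{[(tert-butyldimethylsilyl)oxy]methyl}-7,11,15-trimethylhexadeca-2,6,10,14-tetraen-1-yl]-5-oxotetrahydrofuran-3-carboxylic acid | CC(C)=CCC/C(C)=C/CC/C(C)=C/CC/C(CO[Si](C)(C)C(C)(C)C)=C\C[C@H]1OC(=O)C[C@@H]1C(O)=O | intermediate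
22 | dilithium (S)-2-[(R,3E,7E,11E)-4-{[(tert-butyldimethylsilyl)oxy]methyl}-1-hydroxy-8,12,16-trimethylheptadeca-3,7,11,15-tetraen-1-yl]succinate (not isolated) | CC(C)=CCC/C(C)=C/CC/C(C)=C/CC/C(CO[Si](C)(C)C(C)(C)C)=C\C[C@@H](O)[C@@H](C(=O)O[Li])CC(=O)O[Li] | intermediate
23 | bis(triethylsilyl) (S)-2-[(R,3E,7E,11E)-4-{[(tert-butyldimethylsilyl)oxy]methyl}-8,12,16-trimethyl-1-[(triethylsilyl)oxy]heptadeca-3,7,11,15-tetraen-1-yl]succinate (not isolated) | CC(C)=CCC/C(C)=C/CC/C(C)=C/CC/C(CO[Si](C)(C)C(C)(C)C)=C\C[C@@H](O[Si](CC)(CC)CC)[C@@H](C(=O)O[Si](CC)(CC)CC)CC(=O)O[Si](CC)(CC)CC | intermediate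
24 | (S)-2-[(R,3E,7E,11E)-4-{[(tert-butyldimethylsilyl)oxy]methyl}-8,12,16-trimethyl-1-[(triethylsilyl)oxy]heptadeca-3,7,11,15-tetraen-1-yl]succinic acid | CC(C)=CCC/C(C)=C/CC/C(C)=C/CC/C(CO[Si](C)(C)C(C)(C)C)=C\C[C@@H](O[Si](CC)(CC)CC)[C@@H](C(O)=O)CC(O)=O | intermediate
25 | (S)-3-[(R,3E,7E,11E)-4-{[(tert-butyldimethylsilyl)oxy]methyl}-8,12,16-trimethyl-1-[(triethylsilyl)oxy]heptadeca-3,7,11,15-tetraen-1-yl]dihydrofuran-2,5-dione | CC(C)=CCC/C(C)=C/CC/C(C)=C/CC/C(CO[Si](C)(C)C(C)(C)C)=C\C[C@@H](O[Si](CC)(CC)CC)[C@@H]1CC(=O)OC1=O | intermediate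
26 | (S)-3-[(R,3E,7E,11E)-1-hydroxy-4-(hydroxymethyl)-8,12,16-trimethylheptadeca-3,7,11,15-tetraen-1-yl]dihydrofuran-2,5-dione | CC(C)=CCC/C(C)=C/CC/C(C)=C/CC/C(CO)=C\C[C@@H](O)[C@@H]1CC(=O)OC1=O | intermediate
27 | (S)-3-[(R,3E,7E,11E)-4-formyl-1-hydroxy-8,12,16-trimethylheptadeca-3,7,11,15-tetraen-1-yl]dihydrofuran-2,5-dione | CC(C)=CCC/C(C)=C/CC/C(C)=C/CC/C(C=O)=C\C[C@@H](O)[C@@H]1CC(=O)OC1=O | target

**Step count and risks**

Total step count: 16. Longest linear sequence: 14 steps (steps 3–16, from farnesol); steps 1–2 form the side branch to iodide 4.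

Steps most likely to fail:

Step 11. The unstabilised acetate enolate may close the ring sluggishly or unselectively (intermolecular Claisen condensation, 6-endo opening), and the acyl transfer to the thermodynamic lactone may stay incomplete. The fallback sets out from 14 and uses a stabilised carbanion with later reductive removal of the activating group. Esterification of 14 with (phenylsulfonyl)acetic acid (DCC, cat. DMAP, CH2Cl2) should give the epoxy (phenylsulfonyl)acetate F1. The sulfonyl-stabilised carbanion (DBU, CH2Cl2, or Cs2CO3, MeCN, rt) should open the oxirane in the same 5-exo sense under much milder conditions and, after the same acyl transfer, give the α-sulfonyl hydroxymethyl lactone F2. Reductive desulfonylation (Al amalgam, aq. THF, 0 °C) comes back to the route at 19.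

Step 15. The anhydride may hydrolyse, or the freed β-hydroxyl may migrate onto the ring carbonyl, during fluoride-mediated desilylation. The fallback sets out from 24 and closes the anhydride last. Both silyl ethers are removed before ring closure (HF·pyridine buffered with pyridine, THF, 0 °C) to give the dihydroxy diacid F3, which is handled cold and without acidic work-up because γ-hydroxy acids lactonise only slowly near neutral pH. Chemoselective oxidation of the primary allylic alcohol (TEMPO cat., PhI(OAc)2, CH2Cl2/THF) gives the hydroxy diacid enal F4. Cyclodehydration with DCC (1.0 equiv, −20 °C), in which attack of the neighbouring carboxyl on the O-acylisourea is expected to outrun attack by the hydroxyl, arrives directly at 27.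

Step 9. The epoxidation may be slow and its enantioselectivity eroded, as is typical of (Z)-allylic alcohols. The fallback sets out from 13 and replaces asymmetric induction by a resolution. Hydroxyl-directed epoxidation with VO(acac)2/t-BuOOH gives the racemic cis-epoxy alcohol (14 together with its (2R,3S)-enantiomer F5). Lipase-catalysed acyl transfer (Pseudomonas cepacia lipase, vinyl acetate, enzyme screened for the required enantiomer) should acetylate the (2S,3R)-alcohol selectively and leave F5 behind, so the route is rejoined at 15.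

**Further compounds**

F1 | step 11 | [(2S,3R)-3-[(2E,6E,10E)-3-{[(tert-butyldimethylsilyl)oxy]methyl}-7,11,15-trimethylhexadeca-2,6,10,14-tetraen-1-yl]oxiran-2-yl]methyl 2-(phenylsulfonyl)acetate | CC(C)=CCC/C(C)=C/CC/C(C)=C/CC/C(CO[Si](C)(C)C(C)(C)C)=C\C[C@H]1O[C@H]1COC(=O)CS(=O)(=O)c1ccccc1
F2 | step 11 | (4R,5R)-4-(hydroxymethyl)-3-(phenylsulfonyl)-5-[(2E,6E,10E)-3-{[(tert-butyldimethylsilyl)oxy]methyl}-7,11,15-trimethylhexadeca-2,6,10,14-tetraen-1-yl]dihydrofuran-2(3H)-one (both C-3 epimers) | CC(C)=CCC/C(C)=C/CC/C(C)=C/CC/C(CO[Si](C)(C)C(C)(C)C)=C\C[C@H]1OC(=O)C(S(=O)(=O)c2ccccc2)[C@@H]1CO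
F3 | step 15 | (S)-2-[(R,3E,7E,11E)-1-hydroxy-4-(hydroxymethyl)-8,12,16-trimethylheptadeca-3,7,11,15-tetraen-1-yl]succinic acid | CC(C)=CCC/C(C)=C/CC/C(C)=C/CC/C(CO)=C\C[C@@H](O)[C@@H](C(O)=O)CC(O)=O
F4 | step 15 | (S)-2-[(R,3E,7E,11E)-4-formyl-1-hydroxy-8,12,16-trimethylheptadeca-3,7,11,15-tetraen-1-yl]succinic acid | CC(C)=CCC/C(C)=C/CC/C(C)=C/CC/C(C=O)=C\C[C@@H](O)[C@@H](C(O)=O)CC(O)=O
F5 | step 9 | [(2R,3S)-3-[(2E,6E,10E)-3-{[(tert-butyldimethylsilyl)oxy]methyl}-7,11,15-trimethylhexadeca-2,6,10,14-tetraen-1-yl]oxiran-2-yl]methanol (enantiomer of 14) | CC(C)=CCC/C(C)=C/CC/C(C)=C/CC/C(CO[Si](C)(C)C(C)(C)C)=C\C[C@@H]1O[C@@H]1CO
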